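The route cuts both C3–ring B bonds back to a C2-symmetric bis-flavanone. Ring B, the central benzene, is fused at C8a–C3a and C7a–C4a to two identical, equally configured trans-2-aryl-dihydrofurans (O1–C2–C3 and O7–C6–C5) that flank C4. A twofold oxidative 1,2-shift moves the ring B carbons from the two ketone carbons to the α-carbons, contracts both pyranones at once and relays the catalyst-set C2 and C6 configuration to C3 and C5 as esters, which later give way to aryl groups. The precursor is the (2R,8R)-bis-flavanone 9, whose C5 methyl group already bears the phosphonate needed for the stilbene, so that no radical bromination is required once electron-rich arenes are present.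

Key step: step 7

Remark: locants follow pyrano[3,2-g]chromene numbering for 5–10 and benzo[1,2-b:5,4-b′]difuran numbering for 11–19.
Remark: ring B is built from orcinol dimethyl ether (1), because both acetyl groups must enter beside the methyl group and the free diphenol is liable to take the second acyl group between its hydroxyl groups.
Remark: it is assumed that the (S)-pyridine-oxazoline ligand directs the aryl group to the same enone face as in its additions to cyclic enones, which corresponds to R at C2 and C8; if the sense proves opposite, the (R)-ligand is used.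

Step 1
Reactants: 1 1,3-dimethoxy-5-methylbenzene (3,5-dimethoxytoluene)
Product: 2 1,1′-(4,6-dimethoxy-2-methyl-1,3-phenylene)di(ethan-1-one)
Conditions: AcCl (3 equiv), AlCl3 (3 equiv), CH2Cl2, −10 °C → rt
Reagents that add atoms: acetyl chloride, CC(Cl)=O
Why: Twofold Friedel–Crafts acylation in which each acetyl group should enter para to one methoxy group and beside the methyl group, the position between the two methoxy groups being the most hindered, while the first acetyl group is twisted out of conjugation by its two ortho neighbours and so leaves the ring reactive enough for the second acylation.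

Step 2
Reactants: 2 1,1′-(4,6-dimethoxy-2-methyl-1,3-phenylene)di(ethan-1-one)
Product: 3 1,1′-(4,6-dihydroxy-2-methyl-1,3-phenylene)di(ethan-1-one)
Conditions: BCl3 (3 equiv), CH2Cl2, −78 → 0 °C; then H2O
Reagents that add atoms: none
Why: Chelation-directed ether cleavage, in which BCl3 bound to a ketone oxygen removes only the methyl group of the neighbouring methoxy group, and in 2 both methoxy groups lie ortho to an acetyl group.

Step 3
Reactants: 3 1,1′-(4,6-dihydroxy-2-methyl-1,3-phenylene)di(ethan-1-one)
Product: 5 5-methyl-4H,6H-pyrano[3,2-g]chromene-4,6-dione, via bis-enaminone 4 (not isolated)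
Conditions: Me2NCH(OMe)2 (4 equiv), toluene, 100 °C; then conc. HCl, CH2Cl2, 40 °C
Reagents that add atoms: N,N-dimethylformamide dimethyl acetal, COC(OC)N(C)C
Why: Enaminone route to chromones, in which each acetyl methyl group condenses with the amide acetal and acid then brings about conjugate addition of the neighbouring phenol with loss of dimethylamine; no stereocentre is formed.

Step 4
Reactants: 5 5-methyl-4H,6H-pyrano[3,2-g]chromene-4,6-dione
Product: 6 5-(bromomethyl)-4H,6H-pyrano[3,2-g]chromene-4,6-dione
Conditions: NBS (1.05 equiv), AIBN (cat.), PhCF3, 85 °C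
Reagents that add atoms: N-bromosuccinimide, O=C1CCC(=O)N1Br
Why: Wohl–Ziegler bromination at the stage where the methyl group holds the only sp3 C–H bonds and the two carbonyl groups deactivate ring B toward electrophilic bromination, which is why it is placed before any benzylic ether or electron-rich aryl group exists.

Step 5
Reactants: 6 5-(bromomethyl)-4H,6H-pyrano[3,2-g]chromene-4,6-dione
Product: 7 diethyl [(4,6-dioxo-4H,6H-pyrano[3,2-g]chromen-5-yl)methyl]phosphonate
Conditions: P(OEt)3 (neat), 120 °C
Reagents that add atoms: triethyl phosphite, CCOP(OCC)OCC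
Why: Michaelis–Arbuzov reaction of the benzylic bromide, with the neutral phosphite not expected to add to the chromone enones in the absence of an activator.

Step 6
Reactants: 7 diethyl [(4,6-dioxo-4H,6H-pyrano[3,2-g]chromen-5-yl)methyl]phosphonate; 8 4-methoxyphenylboronic acid
Product: 9 diethyl {[(2R,8R)-2,8-bis(4-methoxyphenyl)-4,6-dioxo-2,3,7,8-tetrahydro-4H,6H-pyrano[3,2-g]chromen-5-yl]methyl}phosphonate
Conditions: Pd(OCOCF3)2 (10 mol%), (S)-4-tert-butyl-2-(pyridin-2-yl)-4,5-dihydrooxazole (12 mol%), NH4PF6 (60 mol%), H2O (10 equiv), 8 (4 equiv), ClCH2CH2Cl, 60 °C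
Reagents that add atoms: none
Why: Asymmetric conjugate addition of an arylboronic acid to a chromone under divalent palladium with a pyridine-oxazoline ligand, in which the tert-butyl group of the ligand shields one enone face during insertion into the aryl–palladium bond, so each of C2 and C8 is set independently by the catalyst and most minor-face events should end in the separable meso isomer, leaving the (2R,8R) isomer enriched.

Step 7
Reactants: 9 diethyl {[(2R,8R)-2,8-bis(4-methoxyphenyl)-4,6-dioxo-2,3,7,8-tetrahydro-4H,6H-pyrano[3,2-g]chromen-5-yl]methyl}phosphonate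
Product: 11 dimethyl (2R,3R,5R,6R)-4-[(diethoxyphosphoryl)methyl]-2,6-bis(4-methoxyphenyl)-2,3,5,6-tetrahydrobenzo[1,2-b:5,4-b′]difuran-3,5-dicarboxylate, via bis(methyl enol ether) 10 (not isolated)
Conditions: PhI(OAc)2 (2.4 equiv), conc. H2SO4 (3 equiv), HC(OMe)3, 0 °C → rt; then aq. NaHCO3
Reagents that add atoms: trimethyl orthoformate, COC(OC)OC; water (work-up), O
Why: Acid and the orthoester turn each ketone into its methyl enol ether (10), whose C3 or C7 carbon attacks the trivalent iodine; methanol adds at the former carbonyl carbon, and the ring B carbon (C4a or C5a) then shifts from that carbon to the iodine-bearing carbon as iodobenzene leaves, giving a dimethoxycarbenium ion that ends as the methyl ester. The closest known reaction is the oxidative ring contraction of flavanones to methyl trans-2-aryl-2,3-dihydrobenzofuran-3-carboxylates with PhI(OAc)2 or Tl(NO3)3 in trimethyl orthoformate, run here twice on one molecule. Each dihydrofuran ring arises by contraction of a pyranone through this 1,2-aryl shift and not by a cyclisation, so no ring-closure mode in the Baldwin sense applies. C2 and C6 are not touched and keep the configuration from step 6, and the new C3 and C5 centres are controlled by them, since the shifting bond must lie anti to a C–I bond that is equatorial and trans to the equatorial aryl group, and the enolisable ester can in any case settle trans. The step needs ring B to migrate in preference to the 4-methoxyphenyl group, which is secured by the ether oxygens ortho and para to C4a and C5a, by the dialkoxy-stabilised cation left behind, and by the fact that an aryl shift from C2 would require aryl and iodine both axial. Cold addition and only a slight excess of oxidant should limit acid opening of the benzylic ethers and attack of the oxidant on the anisyl rings.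

Step 8
Reactants: 11 dimethyl (2R,3R,5R,6R)-4-[(diethoxyphosphoryl)methyl]-2,6-bis(4-methoxyphenyl)-2,3,5,6-tetrahydrobenzo[1,2-b:5,4-b′]difuran-3,5-dicarboxylate
Product: 12 (2R,3R,5R,6R)-4-[(diethoxyphosphoryl)methyl]-2,6-bis(4-methoxyphenyl)-2,3,5,6-tetrahydrobenzo[1,2-b:5,4-b′]difuran-3,5-dicarboxylic acid
Conditions: LiOH·H2O (8 equiv), THF/MeOH/H2O, 40 °C; then 1 M HCl
Reagents that add atoms: lithium hydroxide, [Li+].[OH-]
Why: Saponification of the two methyl esters, in which the epimerisable C3 and C5 centres already hold the more stable trans arrangement and the diethyl phosphonate should resist hydroxide under these conditions.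

Step 9
Reactants: 12 (2R,3R,5R,6R)-4-[(diethoxyphosphoryl)methyl]-2,6-bis(4-methoxyphenyl)-2,3,5,6-tetrahydrobenzo[1,2-b:5,4-b′]difuran-3,5-dicarboxylic acid
Product: 13 bis(1,3-dioxoisoindolin-2-yl) (2R,3R,5R,6R)-4-[(diethoxyphosphoryl)methyl]-2,6-bis(4-methoxyphenyl)-2,3,5,6-tetrahydrobenzo[1,2-b:5,4-b′]difuran-3,5-dicarboxylate
Conditions: N-hydroxyphthalimide (2.4 equiv), DIC (2.4 equiv), DMAP (0.2 equiv), CH2Cl2, rt
Reagents that add atoms: N-hydroxyphthalimide, O=C1c2ccccc2C(=O)N1O
Why: Carbodiimide esterification of Steglich type gives the redox-active esters, and any epimerisation at C3 or C5 is of no consequence because these centres become radicals in step 11.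

Step 10
Reactants: 14 1-bromo-3,5-dimethoxybenzene
Product: 16 (3,5-dimethoxyphenyl)zinc chloride (LiCl complex, THF solution), via arylmagnesium bromide 15 (not isolated)
Conditions: Mg, LiCl, THF, rt; then ZnCl2 (1.0 M in THF), 0 °C → rt
Reagents that add atoms: zinc chloride, Cl[Zn]Cl
Why: LiCl-assisted magnesium insertion into the aryl bromide followed by transmetalation to zinc, a standard preparation of arylzinc halides.

Step 11
Reactants: 13 bis(1,3-dioxoisoindolin-2-yl) (2R,3R,5R,6R)-4-[(diethoxyphosphoryl)methyl]-2,6-bis(4-methoxyphenyl)-2,3,5,6-tetrahydrobenzo[1,2-b:5,4-b′]difuran-3,5-dicarboxylate; 16 (3,5-dimethoxyphenyl)zinc chloride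
Product: 17 diethyl {[(2R,3R,5R,6R)-3,5-bis(3,5-dimethoxyphenyl)-2,6-bis(4-methoxyphenyl)-2,3,5,6-tetrahydrobenzo[1,2-b:5,4-b′]difuran-4-yl]methyl}phosphonate
Conditions: NiCl2·glyme (40 mol%), 4,4′-di-tert-butyl-2,2′-bipyridine (80 mol%), 16 (6 equiv), THF/DMF, rt
Reagents that add atoms: none
Why: Nickel-catalysed decarboxylative Negishi-type arylation of redox-active esters, in which single-electron reduction of each ester releases CO2 and a benzylic C3 or C5 radical that is captured by the arylnickel species and coupled on the face away from the neighbouring C2 or C6 aryl group, so both new aryl groups should end trans.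

Step 12
Reactants: 17 diethyl {[(2R,3R,5R,6R)-3,5-bis(3,5-dimethoxyphenyl)-2,6-bis(4-methoxyphenyl)-2,3,5,6-tetrahydrobenzo[1,2-b:5,4-b′]difuran-4-yl]methyl}phosphonate; 18 2,4-dimethoxybenzaldehyde
Product: 19 (2R,3R,5R,6R)-4-[(E)-2-(2,4-dimethoxyphenyl)ethenyl]-3,5-bis(3,5-dimethoxyphenyl)-2,6-bis(4-methoxyphenyl)-2,3,5,6-tetrahydrobenzo[1,2-b:5,4-b′]difuran
Conditions: KOt-Bu (1.5 equiv), THF, 0 °C; then 18 (1.5 equiv), 0 °C → rt; aq. NH4Cl
Reagents that add atoms: none
Why: Horner–Wadsworth–Emmons olefination of the benzylic phosphonate anion with an aromatic aldehyde, which should give the E-stilbene, the diarylmethine hydrogens at C3 and C5 being much less acidic than the phosphonate CH2 group.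

Step 13
Reactants: 19 (2R,3R,5R,6R)-4-[(E)-2-(2,4-dimethoxyphenyl)ethenyl]-3,5-bis(3,5-dimethoxyphenyl)-2,6-bis(4-methoxyphenyl)-2,3,5,6-tetrahydrobenzo[1,2-b:5,4-b′]difuran
Product: 20 octa-O-methyl ether of the target (seven-membered ring closed; new CH(2,4-dimethoxyphenyl) centre R)
Conditions: MeSO3H (2 equiv), CH2Cl2 (0.005 M), −20 → 0 °C
Reagents that add atoms: none
Why: Intramolecular Friedel–Crafts alkylation (7-endo-trig) in which the acid protonates the stilbene at the carbon next to ring B, the cation stabilised by the 2,4-dimethoxyphenyl group is trapped by the ortho carbon of a neighbouring 3,5-dimethoxyphenyl ring (the two rings are equivalent through the C2 axis), and the new centre should form with the 2,4-dimethoxyphenyl group pseudo-equatorial and anti to the O–CH carbon of the adjacent furan across the seven-membered ring, as in acid-induced closures of stilbene-bearing 3-aryl-dihydrobenzofurans of this class.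

Step 14
Reactants: 20 octa-O-methyl ether of the target
Product: 21 CNP0154047.1 (target)
Conditions: BBr3 (24 equiv), CH2Cl2, −78 °C → rt; then MeOH, H2O
Reagents that add atoms: none
Why: Global cleavage of the eight aryl methyl ethers with BBr3, the usual last step for permethylated oligostilbenes, with cold addition chosen so that the benzylic ethers of the two dihydrofurans are not ionised and no stereocentre is disturbed.

Compound list
1 | 1,3-dimethoxy-5-methylbenzene (3,5-dimethoxytoluene) | Cc1cc(OC)cc(OC)c1 | starting material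
2 | 1,1′-(4,6-dimethoxy-2-methyl-1,3-phenylene)di(ethan-1-one) | CC(=O)c1c(C)c(C(C)=O)c(OC)cc1OC | intermediate
3 | 1,1′-(4,6-dihydroxy-2-methyl-1,3-phenylene)di(ethan-1-one) | CC(=O)c1c(C)c(C(C)=O)c(O)cc1O | intermediate
4 | (2E,2′E)-1,1′-(4,6-dihydroxy-2-methyl-1,3-phenylene)bis[3-(dimethylamino)prop-2-en-1-one] (not isolated) | CN(C)/C=C/C(=O)c1c(C)c(C(=O)/C=C/N(C)C)c(O)cc1O | intermediate
5 | 5-methyl-4H,6H-pyrano[3,2-g]chromene-4,6-dione | Cc1c2C(=O)C=COc2cc2OC=CC(=O)c12 | intermediate
6 | 5-(bromomethyl)-4H,6H-pyrano[3,2-g]chromene-4,6-dione | BrCc1c2C(=O)C=COc2cc2OC=CC(=O)c12 | intermediate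
7 | diethyl [(4,6-dioxo-4H,6H-pyrano[3,2-g]chromen-5-yl)methyl]phosphonate | CCOP(=O)(OCC)Cc1c2C(=O)C=COc2cc2OC=CC(=O)c12 | intermediate
8 | 4-methoxyphenylboronic acid | COc1ccc(B(O)O)cc1 | starting material
9 | diethyl {[(2R,8R)-2,8-bis(4-methoxyphenyl)-4,6-dioxo-2,3,7,8-tetrahydro-4H,6H-pyrano[3,2-g]chromen-5-yl]methyl}phosphonate | COc1ccc([C@H]2CC(=O)c3c(O2)cc2c(C(=O)C[C@H](c4ccc(OC)cc4)O2)c3CP(=O)(OCC)OCC)cc1 | intermediate
10 | diethyl {[(2R,8R)-4,6-dimethoxy-2,8-bis(4-methoxyphenyl)-2H,8H-pyrano[3,2-g]chromen-5-yl]methyl}phosphonate (not isolated) | COc1ccc([C@H]2C=C(OC)c3c(O2)cc2c(C(OC)=C[C@H](c4ccc(OC)cc4)O2)c3CP(=O)(OCC)OCC)cc1 | intermediate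
11 | dimethyl (2R,3R,5R,6R)-4-[(diethoxyphosphoryl)methyl]-2,6-bis(4-methoxyphenyl)-2,3,5,6-tetrahydrobenzo[1,2-b:5,4-b′]difuran-3,5-dicarboxylate (trans,trans) | COc1ccc([C@@H]2Oc3cc4c(c(CP(=O)(OCC)OCC)c3[C@H]2C(=O)OC)[C@@H](C(=O)OC)[C@H](c2ccc(OC)cc2)O4)cc1 | intermediate
12 | (2R,3R,5R,6R)-4-[(diethoxyphosphoryl)methyl]-2,6-bis(4-methoxyphenyl)-2,3,5,6-tetrahydrobenzo[1,2-b:5,4-b′]difuran-3,5-dicarboxylic acid | COc1ccc([C@@H]2Oc3cc4c(c(CP(=O)(OCC)OCC)c3[C@H]2C(=O)O)[C@@H](C(=O)O)[C@H](c2ccc(OC)cc2)O4)cc1 | intermediate
13 | bis(1,3-dioxoisoindolin-2-yl) (2R,3R,5R,6R)-4-[(diethoxyphosphoryl)methyl]-2,6-bis(4-methoxyphenyl)-2,3,5,6-tetrahydrobenzo[1,2-b:5,4-b′]difuran-3,5-dicarboxylate | COc1ccc([C@@H]2Oc3cc4c(c(CP(=O)(OCC)OCC)c3[C@H]2C(=O)ON5C(=O)c6ccccc6C5=O)[C@@H](C(=O)ON5C(=O)c6ccccc6C5=O)[C@H](c2ccc(OC)cc2)O4)cc1 | intermediate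
14 | 1-bromo-3,5-dimethoxybenzene | COc1cc(Br)cc(OC)c1 | starting material
15 | (3,5-dimethoxyphenyl)magnesium bromide (not isolated) | COc1cc(OC)cc([Mg]Br)c1 | intermediate
16 | (3,5-dimethoxyphenyl)zinc chloride | COc1cc(OC)cc([Zn]Cl)c1 | intermediate
17 | diethyl {[(2R,3R,5R,6R)-3,5-bis(3,5-dimethoxyphenyl)-2,6-bis(4-methoxyphenyl)-2,3,5,6-tetrahydrobenzo[1,2-b:5,4-b′]difuran-4-yl]methyl}phosphonate | COc1ccc([C@@H]2Oc3cc4c(c(CP(=O)(OCC)OCC)c3[C@H]2c2cc(OC)cc(OC)c2)[C@@H](c2cc(OC)cc(OC)c2)[C@H](c2ccc(OC)cc2)O4)cc1 | intermediate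
18 | 2,4-dimethoxybenzaldehyde | COc1ccc(C=O)c(OC)c1 | starting material
19 | (2R,3R,5R,6R)-4-[(E)-2-(2,4-dimethoxyphenyl)ethenyl]-3,5-bis(3,5-dimethoxyphenyl)-2,6-bis(4-methoxyphenyl)-2,3,5,6-tetrahydrobenzo[1,2-b:5,4-b′]difuran | COc1ccc([C@@H]2Oc3cc4c(c(/C=C/c5ccc(OC)cc5OC)c3[C@H]2c2cc(OC)cc(OC)c2)[C@@H](c2cc(OC)cc(OC)c2)[C@H](c2ccc(OC)cc2)O4)cc1 | intermediate
20 | octa-O-methyl ether of the target: core of 19 in which C2 of one 3,5-dimethoxyphenyl ring is bonded to the former stilbene carbon bearing the 2,4-dimethoxyphenyl group (R), closing a seven-membered ring with the ring B CH2 group; R at both O–CH and both aryl-CH carbons of the furans | COc1ccc([C@@H]2Oc3cc4c5c(c3[C@H]2c2cc(OC)cc(OC)c2)C[C@H](c2ccc(OC)cc2OC)c2c(OC)cc(OC)cc2[C@H]5[C@H](c2ccc(OC)cc2)O4)cc1 | intermediate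
21 | CNP0154047.1: octaphenol of 20 with the same five R centres | Oc1ccc([C@@H]2Oc3cc4c5c(c3[C@H]2c2cc(O)cc(O)c2)C[C@H](c2ccc(O)cc2O)c2c(O)cc(O)cc2[C@H]5[C@H](c2ccc(O)cc2)O4)cc1 | target

Total step count: 14. Longest linear sequence: 13 steps (steps 1–9 and 11–14, from 1).

Steps most likely to fail

Step 7. The 4-methoxyphenyl group may shift from C2 in place of the ring B carbon, the strong acid may open a benzylic ether with loss of configuration, the oxidant may attack the anisyl rings, or the second contraction may stall. The fallback replaces the oxidative shift by a Wolff ring contraction, in which only the ring B carbon can migrate. It sets out from 9: nitrosation at C3 and C7 (isoamyl nitrite, HCl, THF/EtOH, 0 °C) should give the 3,7-bis(hydroxyimino) diketone F1; a Forster reaction (NH2Cl made from aqueous NH3 and NaOCl, NaOH, 0 °C) should turn it into the 3,7-bis(diazo) diketone F2; irradiation at 365 nm in methanol should contract both rings, giving at first the product of enol protonation anti to the aryl groups, the cis,cis-diester F3; NaOMe in MeOH should then epimerise C3 and C5 to the trans,trans-diester 11, where the route is rejoined.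

Step 11. The hindered benzylic radicals may dimerise or abstract hydrogen before capture at nickel, and the arylzinc reagent may attack the activated ester carbonyl groups. The fallback is a decarboxylative arylation under dual photoredox and nickel catalysis, which uses the free acid and the aryl bromide and needs no organometallic reagent. It sets out from 12 and 14: Ir[dF(CF3)ppy]2(dtbbpy)PF6 (2 mol%), NiCl2·glyme (20 mol%), 4,4′-di-tert-butyl-2,2′-bipyridine (30 mol%), Cs2CO3, DMF, blue light, rt should give 17 directly, where the route is rejoined; steps 9 and 10 fall away and no compound outside the list is made (F0).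

Step 1. The second acetyl group may enter between the two methoxy groups or not at all, and AlCl3 may cleave an ether before the second acylation and so change the directing pattern. The fallback fixes both positions by halogenation and cross-coupling. It sets out from 1: NBS (2.1 equiv) in MeCN should brominate both positions para to a methoxy group to give 2,4-dibromo-1,5-dimethoxy-3-methylbenzene F4; twofold Stille coupling with tributyl(1-ethoxyvinyl)stannane (Pd(PPh3)4, toluene, 100 °C) should give the bis(enol ether) 2,4-bis(1-ethoxyethenyl)-1,5-dimethoxy-3-methylbenzene F5; aqueous HCl should hydrolyse it to 2, where the route is rejoined.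

Further compounds
F1 | step 7 | diethyl {[(2S,8S)-3,7-bis(hydroxyimino)-2,8-bis(4-methoxyphenyl)-4,6-dioxo-2,3,7,8-tetrahydro-4H,6H-pyrano[3,2-g]chromen-5-yl]methyl}phosphonate (same spatial arrangement at C2 and C8 as in 9) | COc1ccc([C@H]2C(=NO)C(=O)c3c(O2)cc2c(C(=O)C(=NO)[C@H](c4ccc(OC)cc4)O2)c3CP(=O)(OCC)OCC)cc1
F2 | step 7 | diethyl {[(2S,8S)-3,7-bis(diazo)-2,8-bis(4-methoxyphenyl)-4,6-dioxo-2,3,7,8-tetrahydro-4H,6H-pyrano[3,2-g]chromen-5-yl]methyl}phosphonate | COc1ccc([C@H]2C(=[N+]=[N-])C(=O)c3c(O2)cc2c(C(=O)C(=[N+]=[N-])[C@H](c4ccc(OC)cc4)O2)c3CP(=O)(OCC)OCC)cc1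
F3 | step 7 | dimethyl (2R,3S,5S,6R)-4-[(diethoxyphosphoryl)methyl]-2,6-bis(4-methoxyphenyl)-2,3,5,6-tetrahydrobenzo[1,2-b:5,4-b′]difuran-3,5-dicarboxylate (cis,cis) | COc1ccc([C@@H]2Oc3cc4c(c(CP(=O)(OCC)OCC)c3[C@@H]2C(=O)OC)[C@H](C(=O)OC)[C@H](c2ccc(OC)cc2)O4)cc1
F0 | step 11 | none | none
F4 | step 1 | 2,4-dibromo-1,5-dimethoxy-3-methylbenzene | Cc1c(Br)c(OC)cc(OC)c1Br
F5 | step 1 | 2,4-bis(1-ethoxyethenyl)-1,5-dimethoxy-3-methylbenzene | CCOC(=C)c1c(C)c(C(=C)OCC)c(OC)cc1OC
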